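The methylene bridge C9 is a lone carbon joining C5 of the isocoumarin to C1' of benzene ring A, and each of these carbons is flanked by two ortho substituents. The route cuts both bonds of C9. A palladium-catalysed carbonylative Suzuki–Miyaura coupling inserts carbon monoxide between the two arenes, forming C5–C9 and C9–C1' in one operation. C9 is left as a ketone, which the ortho 6-OH and para 4'-OH later make reducible to CH2. The coupling partners are 5-iodo-8-methoxy-6-(methoxymethoxy)-3-methylisocoumarin and the 2,6-disubstituted ring A boronic acid; their iodine and boron fix both attachment sites.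

Key step: step 10

Remark: the target has no stereocentre and is achiral, so no enantiocontrol is needed; isocoumarin atoms carry plain locants, ring A atoms primed locants (C1' bears the bridge), and C9 is the bridge carbon.

Step 1
Reactants: 1 methyl 2,4-dihydroxy-6-methylbenzoate (methyl orsellinate)
Product: 2 methyl 2-hydroxy-4-(methoxymethoxy)-6-methylbenzoate
Conditions: MOMCl (1.1 equiv), i-Pr2NEt, CH2Cl2, 0 °C to rt
Reagents that add atoms: chloromethyl methyl ether, COCCl
Why: Williamson-type O-alkylation should go to the 4-OH alone, since the 2-OH is locked in a hydrogen bond to the ester carbonyl and is much less nucleophilic.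

Step 2
Reactants: 2 methyl 2-hydroxy-4-(methoxymethoxy)-6-methylbenzoate
Product: 3 methyl 2-methoxy-4-(methoxymethoxy)-6-methylbenzoate
Conditions: MeI, K2CO3, DMF, 40 °C
Reagents that add atoms: iodomethane, CI
Why: Williamson methylation of the remaining chelated phenol under carbonate conditions, to which the acetal and the ester are inert.

Step 3
Reactants: 3 methyl 2-methoxy-4-(methoxymethoxy)-6-methylbenzoate
Product: 6 methyl 2-methoxy-4-(methoxymethoxy)-6-(2-oxopropyl)benzoate, via lithiated toluate 4 (not isolated), via lithium hemiaminal adduct 5 (not isolated)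
Conditions: LDA (1.2 equiv), THF, −78 °C (ester added to base); then MeC(O)N(OMe)Me, −78 °C; aq. NH4Cl
Reagents that add atoms: N-methoxy-N-methylacetamide, CC(=O)N(C)OC
Why: Lateral (benzylic) lithiation of the o-toluate gives a carbanion conjugated with the ester, and its Weinreb-amide acylation stops at the chelated adduct 5, so the ketone is released only on quench and cannot react further.

Step 4
Reactants: 6 methyl 2-methoxy-4-(methoxymethoxy)-6-(2-oxopropyl)benzoate
Product: 8 8-methoxy-6-(methoxymethoxy)-3-methyl-1H-isochromen-1-one, via keto acid 7 (not isolated)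
Conditions: LiOH·H2O (3 equiv), THF/MeOH/H2O, 40 °C; 1 M HCl to pH 4 at 0 °C, extraction; then Ac2O, pyridine, 60 °C
Reagents that add atoms: none
Why: Saponification, helped by the neighbouring enolisable ketone, followed by cyclodehydration of the o-(2-oxopropyl)benzoic acid through its mixed anhydride (enol lactonisation) should build the pyranone under conditions that leave the acid-labile acetal alone.

Step 5
Reactants: 8 8-methoxy-6-(methoxymethoxy)-3-methyl-1H-isochromen-1-one
Product: 9 5-iodo-8-methoxy-6-(methoxymethoxy)-3-methyl-1H-isochromen-1-one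
Conditions: NIS (1.05 equiv), TFA (5 mol %), MeCN, 0 °C, dark
Reagents that add atoms: N-iodosuccinimide, O=C1CCC(=O)N1I
Why: Electrophilic aromatic iodination should favour C5, which is ortho to O6 and para to O8, over C7, which is squeezed between both ether groups, and over C4, which is only an enol-ester carbon; the low acid loading at 0 °C spares the acetal.

Step 6
Reactants: 10 (2-bromo-3-methoxyphenyl)methanol
Product: 11 2-bromo-1-methoxy-3-(methoxymethyl)benzene
Conditions: NaH, MeI, THF, 0 °C to rt
Reagents that add atoms: iodomethane, CI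
Why: Williamson etherification of the primary benzylic alkoxide, with no competing acidic or electrophilic site in the molecule.

Step 7
Reactants: 11 2-bromo-1-methoxy-3-(methoxymethyl)benzene
Product: 13 4-bromo-3-methoxy-5-(methoxymethyl)phenol, via arylboronate 12 (not isolated)
Conditions: [Ir(OMe)(cod)]2 (1.5 mol %), dtbpy (3 mol %), B2pin2 (1.0 equiv), THF, 80 °C; then Oxone, acetone/H2O, rt
Reagents that add atoms: potassium peroxymonosulfate (Oxone), [K+].[O-]S(=O)(=O)OO
Why: Iridium-catalysed C–H borylation is steered by sterics to the only ring C–H with no ortho neighbour (C5, para to bromine), and oxidation of the C–B bond then gives the phenol while the hindered aryl bromide stays intact.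

Step 8
Reactants: 13 4-bromo-3-methoxy-5-(methoxymethyl)phenol
Product: 14 2-bromo-1-methoxy-3-(methoxymethyl)-5-(methoxymethoxy)benzene
Conditions: MOMCl, i-Pr2NEt, CH2Cl2, 0 °C to rt
Reagents that add atoms: chloromethyl methyl ether, COCCl
Why: O-alkylation of the unhindered phenol installs an acetal that tolerates the organolithium and the basic palladium step and is later removed together with the one on the isocoumarin.

Step 9
Reactants: 14 2-bromo-1-methoxy-3-(methoxymethyl)-5-(methoxymethoxy)benzene
Product: 17 [2-methoxy-6-(methoxymethyl)-4-(methoxymethoxy)phenyl]boronic acid, via aryllithium 15 (not isolated), via lithium triisopropoxyborate 16 (not isolated)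
Conditions: n-BuLi (1.05 equiv), THF, −78 °C; B(Oi-Pr)3, −78 °C to rt; aq. NH4Cl (pH ≈ 6); used without chromatography
Reagents that add atoms: triisopropyl borate, CC(C)OB(OC(C)C)OC(C)C; water, O
Why: Bromine–lithium exchange at −78 °C outruns ortho-deprotonation and places the metal exactly at the former C–Br carbon, and borate trapping with near-neutral hydrolysis should give the boronic acid with little protodeboronation.

Step 10
Reactants: 9 5-iodo-8-methoxy-6-(methoxymethoxy)-3-methyl-1H-isochromen-1-one; 17 [2-methoxy-6-(methoxymethyl)-4-(methoxymethoxy)phenyl]boronic acid; 18 carbon monoxide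
Product: 19 8-methoxy-5-[2-methoxy-6-(methoxymethyl)-4-(methoxymethoxy)benzoyl]-6-(methoxymethoxy)-3-methyl-1H-isochromen-1-one
Conditions: 17 (2 equiv), PEPPSI-IPr (5 mol %), Cs2CO3 (3 equiv), CO (4 bar), PhCl (degassed), 80 °C
Reagents that add atoms: none
Why: Oxidative addition of the carbene-ligated Pd(0) into the C5–I bond, migratory insertion of CO to the aroylpalladium(II) species, base-assisted transfer of the ring A aryl group from boron and reductive elimination should deliver the diaryl ketone, so C5–C9 and C9–C1' are made in one operation. The closest known reaction type is the carbonylative Suzuki–Miyaura synthesis of ortho-substituted benzophenones from hindered aryl iodides with bulky carbene–palladium catalysts. No ring is closed and no stereocentre is created. The selectivity needed is carbonylation ahead of direct biaryl coupling: the C5–Pd centre is flanked by the 6-OMOM group and the fused ring (peri C4–H) and is electron-rich, so aryl migration to CO is fast while transmetalation of the 2,6-disubstituted boronic acid onto the uncarbonylated arylpalladium is slow, and CO pressure reinforces this. Regiochemistry is not in question because iodine and boron mark the two carbons to be joined. Protodeboronation of the electron-rich boronic acid is the main competing loss and is countered by anhydrous carbonate in chlorobenzene and the twofold charge of 17.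

Step 11
Reactants: 19 8-methoxy-5-[2-methoxy-6-(methoxymethyl)-4-(methoxymethoxy)benzoyl]-6-(methoxymethoxy)-3-methyl-1H-isochromen-1-one
Product: 20 6-hydroxy-5-[4-hydroxy-2-methoxy-6-(methoxymethyl)benzoyl]-8-methoxy-3-methyl-1H-isochromen-1-one
Conditions: conc. HCl (cat.), MeOH/THF, 40 °C
Reagents that add atoms: none
Why: Acid-catalysed acetal exchange with methanol releases both phenols and carries the CH2OMe units away as dimethoxymethane, so no free formaldehyde electrophile meets the electron-rich rings, while the benzylic methyl ether can only exchange with the solvent degenerately and the lactone is acid-stable.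

Step 12
Reactants: 20 6-hydroxy-5-[4-hydroxy-2-methoxy-6-(methoxymethyl)benzoyl]-8-methoxy-3-methyl-1H-isochromen-1-one
Product: 21 6-hydroxy-5-{[4-hydroxy-2-methoxy-6-(methoxymethyl)phenyl]methyl}-8-methoxy-3-methyl-1H-isochromen-1-one (CNP0481202.0)
Conditions: Et3SiH (6 equiv), TFA/CH2Cl2 (1:3), 0 °C to rt
Reagents that add atoms: none
Why: Ionic hydrogenation: the protonated ketone and then the derived benzhydryl cation are stabilised by the ortho 6-OH and para 8-OMe of the isocoumarin ring and by the para 4'-OH and ortho 2'-OMe of ring A and are reduced twice by the silane to CH2, whereas the CH2OMe group (meta to both ring A oxygens), the lactone and the C3=C4 bond should not react.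

Compound list
1 | methyl 2,4-dihydroxy-6-methylbenzoate (methyl orsellinate) | COC(=O)c1c(C)cc(O)cc1O | starting material
2 | methyl 2-hydroxy-4-(methoxymethoxy)-6-methylbenzoate | COC(=O)c1c(C)cc(OCOC)cc1O | intermediate
3 | methyl 2-methoxy-4-(methoxymethoxy)-6-methylbenzoate | COC(=O)c1c(C)cc(OCOC)cc1OC | intermediate
4 | [3-methoxy-2-(methoxycarbonyl)-5-(methoxymethoxy)phenyl]methyllithium (lithiated toluate, not isolated) | [Li]Cc1cc(OCOC)cc(OC)c1C(=O)OC | intermediate
5 | lithium 1-[3-methoxy-2-(methoxycarbonyl)-5-(methoxymethoxy)phenyl]-2-[methoxy(methyl)amino]propan-2-olate (racemic hemiaminal adduct, not isolated) | [Li+].COC(=O)c1c(CC(C)([O-])N(C)OC)cc(OCOC)cc1OC | intermediate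
6 | methyl 2-methoxy-4-(methoxymethoxy)-6-(2-oxopropyl)benzoate | COC(=O)c1c(CC(C)=O)cc(OCOC)cc1OC | intermediate
7 | 2-methoxy-4-(methoxymethoxy)-6-(2-oxopropyl)benzoic acid (keto acid, not isolated) | OC(=O)c1c(CC(C)=O)cc(OCOC)cc1OC | intermediate
8 | 8-methoxy-6-(methoxymethoxy)-3-methyl-1H-isochromen-1-one | COCOc1cc(OC)c2c(=O)oc(C)cc2c1 | intermediate
9 | 5-iodo-8-methoxy-6-(methoxymethoxy)-3-methyl-1H-isochromen-1-one | COCOc1cc(OC)c2c(=O)oc(C)cc2c1I | intermediate
10 | (2-bromo-3-methoxyphenyl)methanol | OCc1cccc(OC)c1Br | starting material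
11 | 2-bromo-1-methoxy-3-(methoxymethyl)benzene | COCc1cccc(OC)c1Br | intermediate
12 | 2-[4-bromo-3-methoxy-5-(methoxymethyl)phenyl]-4,4,5,5-tetramethyl-1,3,2-dioxaborolane (arylboronate, not isolated) | COCc1cc(B2OC(C)(C)C(C)(C)O2)cc(OC)c1Br | intermediate
13 | 4-bromo-3-methoxy-5-(methoxymethyl)phenol | COCc1cc(O)cc(OC)c1Br | intermediate
14 | 2-bromo-1-methoxy-3-(methoxymethyl)-5-(methoxymethoxy)benzene | COCc1cc(OCOC)cc(OC)c1Br | intermediate
15 | [2-methoxy-6-(methoxymethyl)-4-(methoxymethoxy)phenyl]lithium (aryllithium, not isolated) | [Li]c1c(OC)cc(OCOC)cc1COC | intermediate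
16 | lithium [2-methoxy-6-(methoxymethyl)-4-(methoxymethoxy)phenyl]tri(propan-2-yloxy)borate (not isolated) | [Li+].COCc1cc(OCOC)cc(OC)c1[B-](OC(C)C)(OC(C)C)OC(C)C | intermediate
17 | [2-methoxy-6-(methoxymethyl)-4-(methoxymethoxy)phenyl]boronic acid | COCc1cc(OCOC)cc(OC)c1B(O)O | intermediate
18 | carbon monoxide | [C-]#[O+] | starting material
19 | 8-methoxy-5-[2-methoxy-6-(methoxymethyl)-4-(methoxymethoxy)benzoyl]-6-(methoxymethoxy)-3-methyl-1H-isochromen-1-one | COCc1cc(OCOC)cc(OC)c1C(=O)c1c(OCOC)cc(OC)c2c(=O)oc(C)cc12 | intermediate
20 | 6-hydroxy-5-[4-hydroxy-2-methoxy-6-(methoxymethyl)benzoyl]-8-methoxy-3-methyl-1H-isochromen-1-one | COCc1cc(O)cc(OC)c1C(=O)c1c(O)cc(OC)c2c(=O)oc(C)cc12 | intermediate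
21 | 6-hydroxy-5-{[4-hydroxy-2-methoxy-6-(methoxymethyl)phenyl]methyl}-8-methoxy-3-methyl-1H-isochromen-1-one (achiral) | COCc1cc(O)cc(OC)c1Cc1c(O)cc(OC)c2c(=O)oc(C)cc12 | target

Total step count: 12 steps.
Longest linear sequence: 8 steps (steps 1–5, then 10–12); the ring A branch (steps 6–9) joins at step 10.

Steps most likely to fail

1. Step 10. The doubly ortho-substituted aryl group may transfer from boron too slowly. The boronic acid would then be lost by protodeboronation, or the aroylpalladium would be intercepted by adventitious water or carbonate, or CO-free biaryl coupling would take over. The fallback uses CO stepwise and sets out from 9 and 14. Palladium-catalysed reductive carbonylation of 9 (PdCl2(PPh3)2, CO 1 atm, Et3SiH, Na2CO3, DMF, 80 °C) should give 8-methoxy-6-(methoxymethoxy)-3-methyl-1-oxo-1H-isochromene-5-carbaldehyde F1. Aryllithium 15, generated from 14 as in step 9, is then added slowly to F1 at −78 °C. It should attack the aldehyde far faster than the hindered conjugated lactone and give racemic 5-{hydroxy[2-methoxy-6-(methoxymethyl)-4-(methoxymethoxy)phenyl]methyl}-8-methoxy-6-(methoxymethoxy)-3-methyl-1H-isochromen-1-one F2. Dess–Martin oxidation (NaHCO3, CH2Cl2) of F2 comes back to the route at 19.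

2. Step 5. Iodination may spread to C7 or C4, go on to a di-iodide, or be accompanied by acid-induced loss of the acetal. The fallback sets out from 2 and lets the free 2-OH direct the halogen before the pyranone exists. NIS in MeCN at rt should iodinate para to that phenol and give methyl 6-hydroxy-3-iodo-4-(methoxymethoxy)-2-methylbenzoate F3. Methylation (MeI, K2CO3, DMF) gives methyl 3-iodo-6-methoxy-4-(methoxymethoxy)-2-methylbenzoate F4. LDA at −78 °C, which does not exchange aryl iodides, gives [2-iodo-5-methoxy-6-(methoxycarbonyl)-3-(methoxymethoxy)phenyl]methyllithium F5. N-Methoxy-N-methylacetamide converts this into lithium 1-[2-iodo-5-methoxy-6-(methoxycarbonyl)-3-(methoxymethoxy)phenyl]-2-[methoxy(methyl)amino]propan-2-olate F6, and quench releases methyl 3-iodo-6-methoxy-4-(methoxymethoxy)-2-(2-oxopropyl)benzoate F7. Saponification to 3-iodo-6-methoxy-4-(methoxymethoxy)-2-(2-oxopropyl)benzoic acid F8 and Ac2O/pyridine cyclodehydration, as in step 4, come back to the route at 9.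

3. Step 4. Saponification of the doubly ortho-flanked ester may be slow, and base may instead drive Claisen-type closure of the ketone methyl onto the ester to a naphthalenediol. The fallback sets out from 6 and uses acid. Heating with p-TsOH·H2O in toluene at reflux should effect enol lactonisation, and the methanol set free takes the acetal off as dimethoxymethane, giving 6-hydroxy-8-methoxy-3-methyl-1H-isochromen-1-one F9. Re-protection of F9 (MOMCl, i-Pr2NEt, CH2Cl2) comes back to the route at 8.

Further compounds
F1 | step 10 | 8-methoxy-6-(methoxymethoxy)-3-methyl-1-oxo-1H-isochromene-5-carbaldehyde | COCOc1cc(OC)c2c(=O)oc(C)cc2c1C=O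
F2 | step 10 | 5-{hydroxy[2-methoxy-6-(methoxymethyl)-4-(methoxymethoxy)phenyl]methyl}-8-methoxy-6-(methoxymethoxy)-3-methyl-1H-isochromen-1-one (racemic) | COCc1cc(OCOC)cc(OC)c1C(O)c1c(OCOC)cc(OC)c2c(=O)oc(C)cc12
F3 | step 5 | methyl 6-hydroxy-3-iodo-4-(methoxymethoxy)-2-methylbenzoate | COC(=O)c1c(C)c(I)c(OCOC)cc1O
F4 | step 5 | methyl 3-iodo-6-methoxy-4-(methoxymethoxy)-2-methylbenzoate | COC(=O)c1c(C)c(I)c(OCOC)cc1OC
F5 | step 5 | [2-iodo-5-methoxy-6-(methoxycarbonyl)-3-(methoxymethoxy)phenyl]methyllithium | [Li]Cc1c(I)c(OCOC)cc(OC)c1C(=O)OC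
F6 | step 5 | lithium 1-[2-iodo-5-methoxy-6-(methoxycarbonyl)-3-(methoxymethoxy)phenyl]-2-[methoxy(methyl)amino]propan-2-olate (racemic) | [Li+].COC(=O)c1c(CC(C)([O-])N(C)OC)c(I)c(OCOC)cc1OC
F7 | step 5 | methyl 3-iodo-6-methoxy-4-(methoxymethoxy)-2-(2-oxopropyl)benzoate | COC(=O)c1c(CC(C)=O)c(I)c(OCOC)cc1OC
F8 | step 5 | 3-iodo-6-methoxy-4-(methoxymethoxy)-2-(2-oxopropyl)benzoic acid | OC(=O)c1c(CC(C)=O)c(I)c(OCOC)cc1OC
F9 | step 4 | 6-hydroxy-8-methoxy-3-methyl-1H-isochromen-1-one | COc1cc(O)cc2cc(C)oc(=O)c12
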